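**Plan**
1. Cuts: the hydroquinone ring is opened at C1'–C2', C5'–C6' and C4'–C5' (carbene–alkyne benzannulation). Then the acetal carbon–C6' bond, C9–C11, C8–CH3, C10–CH3 and both C4–CH3 bonds are cut, leading back to 6-methoxy-1-tetralone.
2. Enabling feature: on the aromatic ring, C11 (on C1') and the formyl carbon (on C6') sit on neighbouring carbons, each flanked by an oxygen-bearing carbon (C2', C5'), and C3'/C4' are CH. An internal alkyne C1'≡C6', one CO (C5') and a methoxy(vinyl)carbene (C2', C3', C4') supply exactly this pattern.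
3. Forward order: ring A is present from the start; ring B is the anisole ring, uncovered as an enone by Birch reduction; the methyl groups and the C11 propargyl chain are attached; the aromatic ring is built last and unmasked in two steps.
4. Stereochemistry: C5 comes from a catalytic enantioselective β,γ→α,β enone isomerisation. C10, C9 and C8 follow by substrate control, each carbon substituent entering on the convex face of the cis-decalin (C10 methyl syn to H5; C11 and the C8 methyl cis to the angular methyl, hydroxyl trans).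
5. A chair-type cation–olefin cyclisation of a 7Z polyene would place C11 trans to the C10 methyl, so C9 and C8 are set on the preformed cis-decalin instead.

Key step: step 10

Numbering: drimane numbering for the decalin (C4 gem-dimethyl carbon, C5/C10 ring fusion, C8 carbinol carbon, C9 the CH bearing C11); C1'–C6' for the arene (C1' on C11, C2'/C5' oxygenated, C6' formylated).
For the amine of step 3, the pseudoenantiomer that gives the 4aR enone is chosen by trial.

**Step 1**
Reactants: 1 6-methoxy-3,4-dihydronaphthalen-1(2H)-one (6-methoxy-1-tetralone)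
Product: 2 6-methoxy-1,1-dimethyl-1,2,3,4-tetrahydronaphthalene
Conditions: Me2Zn, TiCl4, CH2Cl2, −40 °C to rt
Reagents that add atoms: dimethyltitanium dichloride (formed in the flask from Me2Zn and TiCl4), C[Ti](C)(Cl)Cl
Why: Reetz geminal dimethylation, in which methyl transfer to the carbonyl, ionisation of the titanium alkoxide to a benzylic cation stabilised by the para methoxy group and a second methyl transfer turn C=O into the CMe2 group that becomes C4.

**Step 2**
Reactants: 2 6-methoxy-1,1-dimethyl-1,2,3,4-tetrahydronaphthalene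
Product: 4 5,5-dimethyl-3,4,5,6,7,8-hexahydronaphthalen-2(1H)-one, via dihydroanisole 3 (not isolated)
Conditions: Li, NH3 (l), t-BuOH, THF, −33 °C; then (CO2H)2, MeOH/H2O, rt
Reagents that add atoms: water, O
Why: Birch reduction of the anisole keeps the enol ether and the tetrasubstituted ring-fusion alkene, and oxalic acid hydrolyses the enol ether to the achiral β,γ-unsaturated ketone without moving the double bond.

**Step 3**
Reactants: 4 5,5-dimethyl-3,4,5,6,7,8-hexahydronaphthalen-2(1H)-one
Product: 5 (4aR)-5,5-dimethyl-4,4a,5,6,7,8-hexahydronaphthalen-2(3H)-one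
Conditions: 9-amino-9-deoxy-epi-quinine or 9-amino-9-deoxy-epi-quinidine (10 mol %, whichever delivers 4aR), PhCO2H (20 mol %), toluene, 0 °C
Reagents that add atoms: none
Why: Amine-catalysed enantioselective olefin isomerisation of a Birch-derived cyclohex-3-enone, in which the primary amine forms the iminium ion, α-deprotonation gives the dienamine and the protonated quinuclidine delivers the γ-proton to one face of C4a, which sets C5 (R).

**Step 4**
Reactants: 5 (4aR)-5,5-dimethyl-4,4a,5,6,7,8-hexahydronaphthalen-2(3H)-one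
Product: 6 trimethyl{[(4aR,8aS)-5,5,8a-trimethyl-3,4,4a,5,6,7,8,8a-octahydronaphthalen-2-yl]oxy}silane
Conditions: MeMgBr, CuBr·SMe2 (5 mol %), Me3SiCl, HMPA, THF, −78 °C; Et3N, aqueous NaHCO3 work-up
Reagents that add atoms: methylmagnesium bromide, C[Mg]Br; chlorotrimethylsilane, C[Si](C)(C)Cl
Why: Copper-catalysed, silyl chloride-accelerated conjugate addition in which methyl enters C10 from the face of H5, anti to the axial C4 methyl that shields the other face, giving the cis ring fusion (10S), while the enolate is kept as its regiodefined C8–C9 silyl enol ether.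

**Step 5**
Reactants: 6 trimethyl{[(4aR,8aS)-5,5,8a-trimethyl-3,4,4a,5,6,7,8,8a-octahydronaphthalen-2-yl]oxy}silane; 7 3-bromoprop-1-yne (propargyl bromide)
Product: 9 (1R,4aR,8aS)-5,5,8a-trimethyl-1-(prop-2-yn-1-yl)octahydronaphthalen-2(1H)-one, via lithium enolate 8 (not isolated)
Conditions: MeLi (1.0 equiv), THF, 0 °C to rt; then DMPU, 7, −78 to −20 °C
Reagents that add atoms: none
Why: Regiospecific enolate generation by Si–O cleavage and SN2 alkylation, in which the bromide attacks C9 axially on the convex face of the cis-decalin, anti to the pseudoaxial ring A methylene C1, so that C11 lies cis to the angular methyl (9R).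

**Step 6**
Reactants: 9 (1R,4aR,8aS)-5,5,8a-trimethyl-1-(prop-2-yn-1-yl)octahydronaphthalen-2(1H)-one
Product: 10 (1R,2R,4aR,8aS)-2,5,5,8a-tetramethyl-1-(prop-2-yn-1-yl)decahydronaphthalen-2-ol
Conditions: 9 added to MeLi (3 equiv, one of them consumed by the alkyne C–H), Et2O, −78 °C; then H2O
Reagents that add atoms: methyllithium, [Li]C
Why: 1,2-Addition of methyllithium to a hindered cyclohexanone, in which axial approach to C8 is blocked by the syn-axial C1 methylene of ring A, so methyl enters equatorially from the convex face and the hydroxyl ends axial and trans to C11 (8R).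

**Step 7**
Reactants: 10 (1R,2R,4aR,8aS)-2,5,5,8a-tetramethyl-1-(prop-2-yn-1-yl)decahydronaphthalen-2-ol
Product: 11 triethyl{[(1R,2R,4aR,8aS)-2,5,5,8a-tetramethyl-1-(prop-2-yn-1-yl)decahydronaphthalen-2-yl]oxy}silane
Conditions: Et3SiOTf, 2,6-lutidine, CH2Cl2, −78 to 0 °C
Reagents that add atoms: triethylsilyl trifluoromethanesulfonate, CC[Si](CC)(CC)OS(=O)(=O)C(F)(F)F
Why: Silylation of a tertiary alcohol with a silyl triflate and a hindered pyridine base, which keeps the C8 oxygen from trapping the ketene intermediate of step 10.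

**Step 8**
Reactants: 11 triethyl{[(1R,2R,4aR,8aS)-2,5,5,8a-tetramethyl-1-(prop-2-yn-1-yl)decahydronaphthalen-2-yl]oxy}silane; 12 triethyl orthoformate
Product: 14 triethyl{[(1R,2R,4aR,8aS)-1-(4,4-diethoxybut-2-yn-1-yl)-2,5,5,8a-tetramethyldecahydronaphthalen-2-yl]oxy}silane, via alkynylmagnesium bromide 13 (not isolated)
Conditions: EtMgBr, THF, 45 °C; then 12, toluene, 90 °C
Reagents that add atoms: none
Why: Metalation of the terminal alkyne by the Grignard reagent and substitution of one ethoxide of the orthoester by the alkynylmagnesium bromide, the standard preparation of alkynyl aldehyde acetals, which brings in the future formyl carbon in masked form.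

**Step 9**
Reactants: 15 chromium hexacarbonyl; 16 vinylmagnesium bromide
Product: 18 pentacarbonyl[methoxy(vinyl)carbene]chromium, via acyl chromate 17 (not isolated)
Conditions: THF, −78 to 0 °C; then Me3OBF4, CH2Cl2/H2O, 0 °C; used at once
Reagents that add atoms: trimethyloxonium tetrafluoroborate, C[O+](C)C.F[B-](F)(F)F
Why: Fischer carbene synthesis, in which the vinyl nucleophile adds to a CO ligand to give the acyl chromate and the oxonium salt methylates its oxygen.

**Step 10**
Reactants: 14 triethyl{[(1R,2R,4aR,8aS)-1-(4,4-diethoxybut-2-yn-1-yl)-2,5,5,8a-tetramethyldecahydronaphthalen-2-yl]oxy}silane; 18 pentacarbonyl[methoxy(vinyl)carbene]chromium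
Product: 20 2-(diethoxymethyl)-4-methoxy-3-{[(1R,2R,4aR,8aS)-2,5,5,8a-tetramethyl-2-[(triethylsilyl)oxy]decahydronaphthalen-1-yl]methyl}phenol, via tricarbonylchromium arene complex 19 (not isolated)
Conditions: 18 (1.5 equiv), THF, 50 °C, Ar; then air, Et2O, rt
Reagents that add atoms: none
Why: Thermal loss of one CO from 18 lets alkyne 14 coordinate and insert into the Cr=C bond (C1'–C2'), a second CO inserts at the metal-bound alkyne carbon (C6'–C5') to give a chromium-bound dienylketene, and 6π electrocyclisation between the ketene carbon and the vinyl terminus (C5'–C4') closes the ring, which tautomerises to the phenol held on Cr(CO)3 (19) and is released by air. The closest known reaction type is the Dötz benzannulation of alkenyl(alkoxy)carbene chromium complexes with internal alkynes. The one ring formed, the arene, closes by this electrocyclisation; no stereocentre is created and C5, C8, C9 and C10 are untouched. The selectivity needed is benzannulation over cyclopentannulation, furan or cyclobutenone formation, which an alkenyl carbene in an ether solvent should secure, helped by the acetal that keeps the alkyne electron-rich and by the silyl ether that keeps the C8 oxygen away from the ketene. The orientation of alkyne insertion (the acetal-bearing carbon is expected next to the phenolic oxygen) does not matter, because either regioisomer gives the same quinone in step 12.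

**Step 11**
Reactants: 20 2-(diethoxymethyl)-4-methoxy-3-{[(1R,2R,4aR,8aS)-2,5,5,8a-tetramethyl-2-[(triethylsilyl)oxy]decahydronaphthalen-1-yl]methyl}phenol
Product: 21 6-hydroxy-2-{[(1R,2R,4aR,8aS)-2-hydroxy-2,5,5,8a-tetramethyldecahydronaphthalen-1-yl]methyl}-3-methoxybenzaldehyde
Conditions: 1 M HCl, THF, rt
Reagents that add atoms: water, O
Why: Acid hydrolysis of the diethyl acetal and of the tertiary triethylsilyl ether, done while the C2' oxygen is still a methyl ether so that the C8 carbinol cannot close a chroman ring onto it.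

**Step 12**
Reactants: 21 6-hydroxy-2-{[(1R,2R,4aR,8aS)-2-hydroxy-2,5,5,8a-tetramethyldecahydronaphthalen-1-yl]methyl}-3-methoxybenzaldehyde
Product: 23 3,6-dihydroxy-2-{[(1R,2R,4aR,8aS)-2-hydroxy-2,5,5,8a-tetramethyldecahydronaphthalen-1-yl]methyl}benzaldehyde, via formylquinone 22 (not isolated)
Conditions: (NH4)2Ce(NO3)6, MeCN/H2O, 0 °C; then Na2S2O4, H2O/EtOAc, rt
Reagents that add atoms: water, O
Why: Oxidative demethylation of a 4-methoxyphenol by tetravalent cerium (water attacks the oxidised ring at C2' and methanol leaves) gives the quinone, which dithionite reduces at once to the hydroquinone before the electrophilic formylquinone can react further.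

**Compound list**
1 | 6-methoxy-3,4-dihydronaphthalen-1(2H)-one | COc1ccc2c(c1)CCCC2=O | starting material
2 | 6-methoxy-1,1-dimethyl-1,2,3,4-tetrahydronaphthalene | COc1ccc2c(c1)CCCC2(C)C | intermediate
3 | 6-methoxy-1,1-dimethyl-1,2,3,4,5,8-hexahydronaphthalene (dihydroanisole) | COC1=CCC2=C(C1)CCCC2(C)C | intermediate
4 | 5,5-dimethyl-3,4,5,6,7,8-hexahydronaphthalen-2(1H)-one | O=C1CCC2=C(C1)CCCC2(C)C | intermediate
5 | (4aR)-5,5-dimethyl-4,4a,5,6,7,8-hexahydronaphthalen-2(3H)-one | CC1(C)CCCC2=CC(=O)CC[C@H]12 | intermediate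
6 | trimethyl{[(4aR,8aS)-5,5,8a-trimethyl-3,4,4a,5,6,7,8,8a-octahydronaphthalen-2-yl]oxy}silane | CC1(C)CCC[C@@]2(C)[C@@H]1CCC(O[Si](C)(C)C)=C2 | intermediate
7 | 3-bromoprop-1-yne | C#CCBr | starting material
8 | lithium (4aR,8aS)-5,5,8a-trimethyl-3,4,4a,5,6,7,8,8a-octahydronaphthalen-2-olate (lithium enolate) | CC1(C)CCC[C@@]2(C)[C@@H]1CCC(O[Li])=C2 | intermediate
9 | (1R,4aR,8aS)-5,5,8a-trimethyl-1-(prop-2-yn-1-yl)octahydronaphthalen-2(1H)-one | CC1(C)CCC[C@@]2(C)[C@@H]1CCC(=O)[C@@H]2CC#C | intermediate
10 | (1R,2R,4aR,8aS)-2,5,5,8a-tetramethyl-1-(prop-2-yn-1-yl)decahydronaphthalen-2-ol | CC1(C)CCC[C@@]2(C)[C@@H]1CC[C@@](C)(O)[C@@H]2CC#C | intermediate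
11 | triethyl{[(1R,2R,4aR,8aS)-2,5,5,8a-tetramethyl-1-(prop-2-yn-1-yl)decahydronaphthalen-2-yl]oxy}silane | CC1(C)CCC[C@@]2(C)[C@@H]1CC[C@@](C)(O[Si](CC)(CC)CC)[C@@H]2CC#C | intermediate
12 | triethyl orthoformate | CCOC(OCC)OCC | starting material
13 | bromo{3-[(1R,2R,4aR,8aS)-2,5,5,8a-tetramethyl-2-[(triethylsilyl)oxy]decahydronaphthalen-1-yl]prop-1-yn-1-yl}magnesium | CC1(C)CCC[C@@]2(C)[C@@H]1CC[C@@](C)(O[Si](CC)(CC)CC)[C@@H]2CC#C[Mg]Br | intermediate
14 | triethyl{[(1R,2R,4aR,8aS)-1-(4,4-diethoxybut-2-yn-1-yl)-2,5,5,8a-tetramethyldecahydronaphthalen-2-yl]oxy}silane | CC1(C)CCC[C@@]2(C)[C@@H]1CC[C@@](C)(O[Si](CC)(CC)CC)[C@@H]2CC#CC(OCC)OCC | intermediate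
15 | chromium hexacarbonyl | O=C=[Cr](=C=O)(=C=O)(=C=O)(=C=O)=C=O | starting material
16 | vinylmagnesium bromide | C=C[Mg]Br | starting material
17 | bromomagnesium pentacarbonyl(1-oxidoprop-2-en-1-ylidene)chromate (acyl chromate) | C=CC(O[Mg]Br)=[Cr](=C=O)(=C=O)(=C=O)(=C=O)=C=O | intermediate
18 | pentacarbonyl[methoxy(vinyl)carbene]chromium | C=CC(OC)=[Cr](=C=O)(=C=O)(=C=O)(=C=O)=C=O | intermediate
19 | tricarbonylchromium complex of phenol 20 (Cr(CO)3 bound η6 to the new ring) | CC1(C)CCC[C@@]2(C)[C@@H]1CC[C@@](C)(O[Si](CC)(CC)CC)[C@@H]2Cc1c(OC)ccc(O)c1C(OCC)OCC.O=C=[Cr](=C=O)=C=O | intermediate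
20 | 2-(diethoxymethyl)-4-methoxy-3-{[(1R,2R,4aR,8aS)-2,5,5,8a-tetramethyl-2-[(triethylsilyl)oxy]decahydronaphthalen-1-yl]methyl}phenol | CC1(C)CCC[C@@]2(C)[C@@H]1CC[C@@](C)(O[Si](CC)(CC)CC)[C@@H]2Cc1c(OC)ccc(O)c1C(OCC)OCC | intermediate
21 | 6-hydroxy-2-{[(1R,2R,4aR,8aS)-2-hydroxy-2,5,5,8a-tetramethyldecahydronaphthalen-1-yl]methyl}-3-methoxybenzaldehyde | CC1(C)CCC[C@@]2(C)[C@@H]1CC[C@@](C)(O)[C@@H]2Cc1c(OC)ccc(O)c1C=O | intermediate
22 | 2-{[(1R,2R,4aR,8aS)-2-hydroxy-2,5,5,8a-tetramethyldecahydronaphthalen-1-yl]methyl}-3,6-dioxocyclohexa-1,4-diene-1-carbaldehyde (formylquinone) | CC1(C)CCC[C@@]2(C)[C@@H]1CC[C@@](C)(O)[C@@H]2CC1=C(C=O)C(=O)C=CC1=O | intermediate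
23 | 3,6-dihydroxy-2-{[(1R,2R,4aR,8aS)-2-hydroxy-2,5,5,8a-tetramethyldecahydronaphthalen-1-yl]methyl}benzaldehyde | CC1(C)CCC[C@@]2(C)[C@@H]1CC[C@@](C)(O)[C@@H]2Cc1c(O)ccc(O)c1C=O | target

**Totals**
Total step count: 12. Longest linear sequence: 11 steps (steps 1–8 and 10–12, from 6-methoxy-1-tetralone); step 9 is a one-step side branch.

**Steps most likely to fail**

Step 10. The parent vinylcarbene complex may polymerise or decompose before the alkyne inserts, and alkyne insertion without CO uptake may drain material into cyclopentannulation or furan formation. The fallback sets out from 14 and uses the more robust β-silylated complex pentacarbonyl{methoxy[(E)-2-(trimethylsilyl)ethenyl]carbene}chromium F1, made from (E)-(2-bromoethenyl)trimethylsilane with t-BuLi, Cr(CO)6 and then Me3OBF4. Benzannulation with 14 under the conditions of step 10 should be followed by a shift of silicon from carbon to the phenolic oxygen, giving the trimethylsilyl ether of phenol 20, F2. The acid of step 11 removes this silyl group together with the triethylsilyl ether and the acetal, so the route is rejoined at 21.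

Step 6. Facial selectivity may be poor, because the concave face of the ketone is blocked by the ring A methylene while the convex face carries the axial propargyl group next to the carbonyl; enolisation by the basic reagent is a second leak. The fallback covers the case that methyl enters mainly from the concave face. It sets out from 9, which is methylenated with Ph3P=CH2 (from Ph3PCH3Br and KOt-Bu, toluene, 80 °C) to the exocyclic alkene (1S,4aR,8aS)-5,5,8a-trimethyl-2-methylidene-1-(prop-2-yn-1-yl)decahydronaphthalene F3. m-Chloroperbenzoic acid, which follows the same facial preference as methyllithium, then places oxygen where methyl would have gone, giving the spiro-epoxide with oxygen trans to the propargyl group F4. LiEt3BH (THF, 0 °C) opens the epoxide at its CH2 terminus and returns the route to 10.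

Step 5. Alkylation at the neopentyl-type enolate carbon may be slow, so that proton transfer between enolate and product ketone erodes regio- and stereocontrol or leads to dialkylation; O-alkylation and SN2' attack (allene formation) may also compete. The fallback sets out from 6 and replaces the basic alkylation by a Nicholas reaction. The silyl enol ether is coupled (BF3·OEt2, CH2Cl2, −78 °C) with the cobalt-stabilised propargyl cation generated from hexacarbonyl[μ-(3-methoxyprop-1-yne)]dicobalt F5, itself made from methyl propargyl ether and Co2(CO)8. This should give, again by convex-face attack, the hexacarbonyldicobalt complex of ketone 9, F6. (NH4)2Ce(NO3)6 in acetone at 0 °C releases the alkyne and returns the route to 9.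

**Further compounds**
F1 | step 10 | pentacarbonyl{methoxy[(E)-2-(trimethylsilyl)ethenyl]carbene}chromium | C[Si](C)(C)/C=C/C(OC)=[Cr](=C=O)(=C=O)(=C=O)(=C=O)=C=O
F2 | step 10 | trimethylsilyl ether of phenol 20 | CC1(C)CCC[C@@]2(C)[C@@H]1CC[C@@](C)(O[Si](CC)(CC)CC)[C@@H]2Cc1c(OC)ccc(O[Si](C)(C)C)c1C(OCC)OCC
F3 | step 6 | (1S,4aR,8aS)-5,5,8a-trimethyl-2-methylidene-1-(prop-2-yn-1-yl)decahydronaphthalene | CC1(C)CCC[C@@]2(C)[C@@H]1CCC(=C)[C@@H]2CC#C
F4 | step 6 | spiro-epoxide of F3 at C8 with oxygen trans to the propargyl group | CC1(C)CCC[C@@]2(C)[C@@H]1CC[C@@]3(OC3)[C@@H]2CC#C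
F5 | step 5 | hexacarbonyl[μ-(3-methoxyprop-1-yne)]dicobalt | COCC12C3[Co]1(=C=O)(=C=O)(=C=O)[Co]23(=C=O)(=C=O)=C=O
F6 | step 5 | hexacarbonyldicobalt complex of the alkyne of ketone 9 | CC1(C)CCC[C@@]2(C)[C@@H]1CCC(=O)[C@@H]2CC34C5[Co]3(=C=O)(=C=O)(=C=O)[Co]45(=C=O)(=C=O)=C=O
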